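**Retrosynthetic overview**
1. Feature: the tetrahydrofuran oxygen joins two fully substituted spiro carbons, C9 of decalin ring B and C13 of the γ-lactone. Only C11–C12 lie between them, and C8 and C16 are the outer neighbours. This O–C9/O–C13 pair is the retron of a 1,5-diene oxidative cyclisation.
2. Ring-B pattern (C6=O, 7β-OH, 8α-CH3) ⇒ 8α-carbinol: C7–O by Rubottom oxidation and epimerisation, C8–H by 6β-OH-directed hydrogenation, C6=O by allylic oxidation of the Δ7 alkene, Δ7 by dehydration and isomerisation.
3. γ-Lactone ⇒ C16–OH + C15 methyl ester. Tetrahydrofuran (C9–O, C13–O) with C8–OH and C16–OH ⇒ methyl labda-8,13(16)-dien-15-oate + permanganate.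
4. C12–C13 ⇒ Negishi coupling of the sclareolide-derived Δ8 C12 iodide with methyl 3-bromobut-3-enoate.
5. Ring order: decalin A/B (from sclareolide) → tetrahydrofuran (step 7) → γ-lactone (step 8).

Key step: step 7

Remark: labdane numbering and α/β descriptors are used. The SMILES is read as (5S,7R,8R,9R,10S,13R), that is 5α-H, 10β-CH3, 9α-O, 8α-CH3, 7β-OH, with C16 cis to C8 on the tetrahydrofuran ring.

**Step 1**
Reactants: 1 (+)-sclareolide
Product: 2 methyl 13,14,15,16-tetranorlabd-8-en-12-oate
Conditions: conc. H2SO4 (cat.), MeOH, reflux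
Reagents that add atoms: methanol, CO
Why: Acid-catalysed lactone methanolysis with E1 dehydration at the tertiary C8 centre, where reversible protonation should drain the Δ7 and Δ8(17) isomers into the tetrasubstituted Δ8 alkene (thermodynamic control) and C5 and C10 stay untouched.

**Step 2**
Reactants: 2 methyl 13,14,15,16-tetranorlabd-8-en-12-oate
Product: 3 13,14,15,16-tetranorlabd-8-en-12-ol
Conditions: LiAlH4, Et2O, 0 °C; aqueous work-up
Reagents that add atoms: none
Why: Standard hydride reduction of an ester to the primary alcohol, to which the isolated tetrasubstituted alkene is inert.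

**Step 3**
Reactants: 3 13,14,15,16-tetranorlabd-8-en-12-ol
Product: 4 12-iodo-13,14,15,16-tetranorlabd-8-ene
Conditions: PPh3, imidazole, I2, CH2Cl2, 0 °C → rt
Reagents that add atoms: iodine, II
Why: Appel-type iodination, an SN2 displacement of the alkoxyphosphonium ion at an unhindered primary carbon, with the iodine bound to phosphine before the alkene is exposed to it.

**Step 4**
Reactants: 5 3-bromobut-3-en-1-ol
Product: 6 3-bromobut-3-enoic acid
Conditions: TEMPO (10 mol %), PhI(OAc)2 (2.2 equiv), MeCN–H2O, rt
Reagents that add atoms: water, O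
Why: Oxoammonium-catalysed oxidation of a primary alcohol through the aldehyde hydrate to the acid, mild enough to leave the vinyl bromide and the β,γ position of the alkene unchanged.

**Step 5**
Reactants: 6 3-bromobut-3-enoic acid
Product: 7 methyl 3-bromobut-3-enoate
Conditions: MeOH, H2SO4 (cat.), rt → 40 °C
Reagents that add atoms: methanol, CO
Why: Fischer esterification, chosen because base-free conditions avoid loss of HBr to the allenoate and migration of the alkene into conjugation.

**Step 6**
Reactants: 4 12-iodo-13,14,15,16-tetranorlabd-8-ene; 7 methyl 3-bromobut-3-enoate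
Product: 9 methyl labda-8,13(16)-dien-15-oate, via alkylzinc iodide 8 (not isolated)
Conditions: Zn dust, I2 (5 mol %), DMA, 40 °C; then 7, PdCl2(dppf) (3 mol %), rt
Reagents that add atoms: none
Why: Negishi sp3–sp2 coupling forms C12–C13; the alkylzinc halide tolerates the ester and its acidic C14 hydrogens, the wide-bite-angle ligand suppresses β-hydride elimination, and the oxidised C15 arrives with the coupling partner, so no oxidant meets the diene before the key step.

**Step 7**
Reactants: 9 methyl labda-8,13(16)-dien-15-oate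
Product: 10 methyl (13R)-8α,16-dihydroxy-9α,13-epoxylabdan-15-oate
Conditions: KMnO4 (powdered, 1.5 equiv), Adogen 464 (10 mol %), AcOH (6 equiv), CH2Cl2, −30 → 0 °C; H2O, filtration through Celite
Reagents that add atoms: potassium permanganate, [K+].[O-][Mn](=O)(=O)=O
Why: Proposed new method: permanganate adds suprafacially in a (3+2) sense to one alkene to give a cyclic manganate ester, whose O–Mn=O unit, after oxidation at the metal, adds in a second intramolecular (3+2) step across the other alkene, so that one oxygen is bonded to both C9 and C13 and hydrolysis frees the C8 and C16 hydroxyls; the closest known reaction type is the permanganate (or Ru/Os-oxo) oxidative cyclisation of 1,5-dienes to cis-2,5-bis(hydroxyalkyl)tetrahydrofurans, established up to trisubstituted alkenes but not on a tetrasubstituted ring alkene. The tetrahydrofuran (O, C9, C11, C12, C13) closes in a 5-exo mode with respect to whichever alkene reacts second, inside a bicyclic metalla-ester. C8 and C9 are set by syn addition to the α face of C8=C9, because the axial C10 methyl covers the β face, the same bias that governs osmylation and epoxidation of drim-8-enes. C13 is set by the metalla-bicycle, which can hold C8–O and C16–O only on the same side of the new ring (cis-2,5), and this is the C9/C13 relation of the target. The open C13=C16 methylene will probably be attacked first and without facial bias, so the relay is expected to run from C13 to the ring: only the 13R ester can reach the α face, whereas the 13S ester would need the blocked β face and should be lost by hydrolysis to the 13,16-diol, which keeps the diastereoselectivity but sacrifices part of the material. The step needs ring closure to outrun hydrolysis and cleavage of the first ester, which is why it is run under phase-transfer conditions with little water, at low temperature and with acetic acid as the proton source.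

**Step 8**
Reactants: 10 methyl (13R)-8α,16-dihydroxy-9α,13-epoxylabdan-15-oate
Product: 11 (13R)-8α-hydroxy-9α,13-epoxylabdan-15,16-olide
Conditions: PPTS (cat.), toluene, 60 °C
Reagents that add atoms: none
Why: Acid-catalysed lactonisation (5-exo-trig transesterification) of the primary C16 hydroxyl onto C15, favoured by the quaternary C13; no stereocentre is touched, and any lactone already formed in step 7 converges here.

**Step 9**
Reactants: 11 (13R)-8α-hydroxy-9α,13-epoxylabdan-15,16-olide
Product: 12 (13R)-9α,13-epoxylabd-8(17)-en-15,16-olide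
Conditions: SOCl2, pyridine, CH2Cl2, −78 → −20 °C
Reagents that add atoms: none
Why: E2-type dehydration through the chlorosulfite: the equatorial 8α leaving group has no antiperiplanar ring hydrogen and C9 is quaternary, so pyridine should remove a C17 hydrogen, and the low temperature keeps a free C8 cation (and a shift from the oxygen-bearing C9) from developing.

**Step 10**
Reactants: 12 (13R)-9α,13-epoxylabd-8(17)-en-15,16-olide
Product: 13 (13R)-9α,13-epoxylabd-7-en-15,16-olide
Conditions: Co(III)(salen)Cl [salen = N,N′-bis(3,5-di-tert-butylsalicylidene)ethylenediamine] (5 mol %), PhSiH3 (10 mol %), benzene, rt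
Reagents that add atoms: none
Why: Cobalt-hydride H-atom-transfer alkene isomerisation: H• adds to C17, the tertiary C8 radical returns a C7 hydrogen to cobalt and gives the trisubstituted alkene under neutral conditions that cannot ionise the allylic C9–O bond.

**Step 11**
Reactants: 13 (13R)-9α,13-epoxylabd-7-en-15,16-olide
Product: 14 (13R)-6-oxo-9α,13-epoxylabd-7-en-15,16-olide
Conditions: Rh2(cap)4 (1 mol %), t-BuOOH (70 % aq., 10 equiv), DCE, 40 °C
Reagents that add atoms: tert-butyl hydroperoxide, CC(C)(C)OO
Why: Radical allylic oxidation with tert-butylperoxyl radicals; C6 is the only allylic methylene (C9 is quaternary, C17 offers only primary C–H) and the tetrahydrofuran has no α-hydrogen, as in the known C6 oxidation of drim-7-enes.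

**Step 12**
Reactants: 14 (13R)-6-oxo-9α,13-epoxylabd-7-en-15,16-olide
Product: 15 (13R)-6β-hydroxy-9α,13-epoxylabd-7-en-15,16-olide
Conditions: NaBH4, CeCl3·7H2O, MeOH, −78 → −40 °C
Reagents that add atoms: none
Why: Luche 1,2-reduction: the axial methyls on C4 and C10 close the β face of C6, so hydride enters from the α face and gives the pseudoaxial 6β-alcohol, while the lactone is not reduced at this temperature.

**Step 13**
Reactants: 15 (13R)-6β-hydroxy-9α,13-epoxylabd-7-en-15,16-olide
Product: 16 (13R)-6β-hydroxy-9α,13-epoxylabdan-15,16-olide with 8α-methyl (8β-H)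
Conditions: [Ir(cod)(PCy3)(py)]PF6 (10 mol %), H2 (1 atm), CH2Cl2, rt
Reagents that add atoms: none
Why: Hydroxyl-directed homogeneous hydrogenation with Crabtree's catalyst: the cationic iridium dihydride binds the pseudoaxial 6β-hydroxyl and delivers both hydrogens to the β face of C7=C8, which places H8 β and the C17 methyl α (equatorial), the opposite of an undirected α-face hydrogenation.

**Step 14**
Reactants: 16 (13R)-6β-hydroxy-9α,13-epoxylabdan-15,16-olide with 8α-methyl
Product: 17 (13R)-6-oxo-9α,13-epoxylabdan-15,16-olide with 8α-methyl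
Conditions: Dess–Martin periodinane, CH2Cl2, 0 °C → rt
Reagents that add atoms: none
Why: Dess–Martin oxidation, accelerated by the relief of the syn-axial strain of the 6β-alcohol; C8 is β to the new carbonyl and cannot epimerise, and the trans ring fusion at C5 is the stable one.

**Step 15**
Reactants: 17 (13R)-6-oxo-9α,13-epoxylabdan-15,16-olide with 8α-methyl
Product: 18 (13R)-6-triethylsilyloxy-9α,13-epoxylabd-6-en-15,16-olide
Conditions: TESOTf (1.2 equiv), Et3N (2 equiv), CH2Cl2, −20 → 0 °C
Reagents that add atoms: triethylsilyl triflate, CC[Si](CC)(CC)OS(=O)(=O)C(F)(F)F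
Why: Soft enolisation, which silylates a ketone faster than a lactone and avoids a lactone enolate that could expel the C13 oxygen; the Δ6 isomer is expected because a Δ5 enol ether would press the silyloxy group against the C4 methyls.

**Step 16**
Reactants: 18 (13R)-6-triethylsilyloxy-9α,13-epoxylabd-6-en-15,16-olide
Product: 20 (13R)-7α-triethylsilyloxy-6-oxo-9α,13-epoxylabdan-15,16-olide, via silyloxy epoxide 19 (not isolated)
Conditions: mCPBA, CH2Cl2–hexane, −20 → 0 °C
Reagents that add atoms: 3-chloroperbenzoic acid, O=C(OO)c1cccc(Cl)c1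
Why: Rubottom oxidation: the peracid should approach C6=C7 from the α face, since the C4 and C10 axial methyls shield the β face over C6, and the silyloxy epoxide opens with 1,4-silyl migration to the axial 7α-silyloxy ketone.

**Step 17**
Reactants: 20 (13R)-7α-triethylsilyloxy-6-oxo-9α,13-epoxylabdan-15,16-olide
Product: 21 (13R)-7β-triethylsilyloxy-6-oxo-9α,13-epoxylabdan-15,16-olide
Conditions: DBU (0.3 equiv), toluene, rt → 45 °C
Reagents that add atoms: none
Why: Base-catalysed epimerisation α to the ketone: the axial 7α-silyloxy group is syn-diaxial to the 9α oxygen, axial reprotonation of the Δ6 enolate from the α face gives the equatorial 7β epimer that thermodynamics also favours, and the silyl group blocks the enediol route to a 7-ketone that could eliminate the C9 oxygen.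

**Step 18**
Reactants: 21 (13R)-7β-triethylsilyloxy-6-oxo-9α,13-epoxylabdan-15,16-olide
Product: 22 (13R)-7β-hydroxy-6-oxo-9α,13-epoxylabdan-15,16-olide (target CNP0291402.1)
Conditions: HF·pyridine, THF, 0 °C
Reagents that add atoms: none
Why: Fluoride-driven desilylation under weakly acidic, base-free conditions, so that neither the α-ketol nor the β-alkoxy lactone is enolised and all six stereocentres are kept.

**Compound list**
1 | (+)-sclareolide | C[C@@]12CC[C@H]3C(C)(C)CCC[C@]3(C)[C@H]1CC(=O)O2 | starting material
2 | methyl 13,14,15,16-tetranorlabd-8-en-12-oate | CC1=C(CC(=O)OC)[C@@]2(C)CCCC(C)(C)[C@@H]2CC1 | intermediate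
3 | 13,14,15,16-tetranorlabd-8-en-12-ol | CC1=C(CCO)[C@@]2(C)CCCC(C)(C)[C@@H]2CC1 | intermediate
4 | 12-iodo-13,14,15,16-tetranorlabd-8-ene | CC1=C(CCI)[C@@]2(C)CCCC(C)(C)[C@@H]2CC1 | intermediate
5 | 3-bromobut-3-en-1-ol | C=C(Br)CCO | starting material
6 | 3-bromobut-3-enoic acid | C=C(Br)CC(=O)O | intermediate
7 | methyl 3-bromobut-3-enoate | C=C(Br)CC(=O)OC | intermediate
8 | (13,14,15,16-tetranorlabd-8-en-12-yl)zinc iodide (not isolated) | CC1=C(CC[Zn]I)[C@@]2(C)CCCC(C)(C)[C@@H]2CC1 | intermediate
9 | methyl labda-8,13(16)-dien-15-oate | CC1=C(CCC(=C)CC(=O)OC)[C@@]2(C)CCCC(C)(C)[C@@H]2CC1 | intermediate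
10 | methyl (13R)-8α,16-dihydroxy-9α,13-epoxylabdan-15-oate | C[C@@]1(O)CC[C@H]2C(C)(C)CCC[C@]2(C)[C@@]12CC[C@](CO)(CC(=O)OC)O2 | intermediate
11 | (13R)-8α-hydroxy-9α,13-epoxylabdan-15,16-olide | C[C@@]1(O)CC[C@H]2C(C)(C)CCC[C@]2(C)[C@@]12CC[C@@]1(COC(=O)C1)O2 | intermediate
12 | (13R)-9α,13-epoxylabd-8(17)-en-15,16-olide | C=C1CC[C@H]2C(C)(C)CCC[C@]2(C)[C@@]12CC[C@@]1(COC(=O)C1)O2 | intermediate
13 | (13R)-9α,13-epoxylabd-7-en-15,16-olide | CC1=CC[C@H]2C(C)(C)CCC[C@]2(C)[C@@]12CC[C@@]1(COC(=O)C1)O2 | intermediate
14 | (13R)-6-oxo-9α,13-epoxylabd-7-en-15,16-olide | CC1=CC(=O)[C@H]2C(C)(C)CCC[C@]2(C)[C@@]12CC[C@@]1(COC(=O)C1)O2 | intermediate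
15 | (13R)-6β-hydroxy-9α,13-epoxylabd-7-en-15,16-olide | CC1=C[C@@H](O)[C@H]2C(C)(C)CCC[C@]2(C)[C@@]12CC[C@@]1(COC(=O)C1)O2 | intermediate
16 | (13R)-6β-hydroxy-9α,13-epoxylabdan-15,16-olide, 8α-methyl | C[C@@H]1C[C@@H](O)[C@H]2C(C)(C)CCC[C@]2(C)[C@@]12CC[C@@]1(COC(=O)C1)O2 | intermediate
17 | (13R)-6-oxo-9α,13-epoxylabdan-15,16-olide, 8α-methyl | C[C@@H]1CC(=O)[C@H]2C(C)(C)CCC[C@]2(C)[C@@]12CC[C@@]1(COC(=O)C1)O2 | intermediate
18 | (13R)-6-triethylsilyloxy-9α,13-epoxylabd-6-en-15,16-olide | C[C@@H]1C=C(O[Si](CC)(CC)CC)[C@H]2C(C)(C)CCC[C@]2(C)[C@@]12CC[C@@]1(COC(=O)C1)O2 | intermediate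
19 | (13R)-6α,7α;9α,13-diepoxy-6β-triethylsilyloxylabdan-15,16-olide (not isolated) | C[C@@H]1[C@@H]3O[C@]3(O[Si](CC)(CC)CC)[C@H]2C(C)(C)CCC[C@]2(C)[C@@]12CC[C@@]1(COC(=O)C1)O2 | intermediate
20 | (13R)-7α-triethylsilyloxy-6-oxo-9α,13-epoxylabdan-15,16-olide | C[C@@H]1[C@H](O[Si](CC)(CC)CC)C(=O)[C@H]2C(C)(C)CCC[C@]2(C)[C@@]12CC[C@@]1(COC(=O)C1)O2 | intermediate
21 | (13R)-7β-triethylsilyloxy-6-oxo-9α,13-epoxylabdan-15,16-olide | C[C@@H]1[C@@H](O[Si](CC)(CC)CC)C(=O)[C@H]2C(C)(C)CCC[C@]2(C)[C@@]12CC[C@@]1(COC(=O)C1)O2 | intermediate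
22 | (13R)-7β-hydroxy-6-oxo-9α,13-epoxylabdan-15,16-olide (CNP0291402.1) | C[C@@H]1[C@@H](O)C(=O)[C@H]2C(C)(C)CCC[C@]2(C)[C@@]12CC[C@@]1(COC(=O)C1)O2 | target

**Step count**
Total: 18 steps.
Longest linear sequence: 16 steps (steps 1–3 and 6–18, from sclareolide). Steps 4–5 form a two-step side branch.

**Steps most likely to fail**

**Step 7.**
- Risk: the second, intramolecular cycloaddition onto the hindered tetrasubstituted alkene may be slower than hydrolysis or oxidative cleavage of the first manganate ester. Only the side chain would then be oxidised.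
- Fallback (known chemistry): it sets out from 9 and comes back at 11.
- Exhaustive osmylation of 9 (OsO4, 2.2 equiv, pyridine; aq. NaHSO3) dihydroxylates both alkenes, the ring alkene from the α face. The 16-hydroxyl closes onto the ester and gives 8α,9α,13-trihydroxylabdan-15,16-olide F1 as both C13 epimers.
- MsCl/Et3N converts the least hindered tertiary hydroxyl into 8α,9α-dihydroxy-13-mesyloxylabdan-15,16-olide F2. This loses the mesylate by E1cB to the butenolide 8α,9α-dihydroxylabd-13-en-15,16-olide F3.
- Catalytic DBU then triggers the 5-exo oxa-Michael addition of the axial 9α-hydroxyl to C13. This gives 11 beside (13S)-8α-hydroxy-9α,13-epoxylabdan-15,16-olide F4, which is separated and re-equilibrated under the same conditions.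
- The price is that C13 is no longer relayed from C9.

**Step 13.**
- Risk: facial selectivity may be poor, because the catalyst may fail to bind the crowded 6β-hydroxyl or be steered to the α face by the ether or lactone oxygens. The acidic iridium hydride may also ionise the doubly allylic system.
- Fallback: it sets out from 15 and comes back at 16.
- Radical hydrogenation by metal-hydride H-atom transfer is used (Mn(dpm)3 cat., PhSiH3, t-BuOOH, i-PrOH, rt).
- H• adds to C7, and the tertiary C8 radical takes up hydrogen along the axial trajectory.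
- The equatorial 8α-methyl would then form under thermodynamic stereocontrol, without any coordination to the substrate.
- New compound on this way: none F0.

**Step 17.**
- Risk: removal of the equatorial H7 may be sluggish. The lactone may enolise in competition, with retro-oxa-Michael opening of the C13–O bond and scrambling of C13.
- Fallback: it avoids all enolate chemistry, sets out from 15 and comes back at 21.
- Epoxidation directed by the pseudoaxial 6β-hydroxyl (VO(acac)2, t-BuOOH) gives (13R)-7β,8β;9α,13-diepoxy-6β-hydroxylabdan-15,16-olide F5, which fixes the 7β C–O bond.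
- Cp2TiCl (from Cp2TiCl2 and Mn) opens the epoxide homolytically at C8, and the tertiary radical loses a C17 hydrogen. The product is (13R)-6β,7β-dihydroxy-9α,13-epoxylabd-8(17)-en-15,16-olide F6.
- Crabtree hydrogenation, now directed by the unhindered allylic 7β-hydroxyl, gives (13R)-6β,7β-dihydroxy-9α,13-epoxylabdan-15,16-olide F7 with the 8α-methyl.
- TESCl/imidazole silylates the less hindered equatorial hydroxyl to (13R)-6β-hydroxy-7β-triethylsilyloxy-9α,13-epoxylabdan-15,16-olide F8.
- Dess–Martin oxidation of F8 gives 21.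

**Further compounds**
F1 | step 7 | 8α,9α,13-trihydroxylabdan-15,16-olide (both C13 epimers) | C[C@@]1(O)CC[C@H]2C(C)(C)CCC[C@]2(C)[C@@]1(O)CCC1(O)COC(=O)C1
F2 | step 7 | 8α,9α-dihydroxy-13-mesyloxylabdan-15,16-olide (both C13 epimers) | C[C@@]1(O)CC[C@H]2C(C)(C)CCC[C@]2(C)[C@@]1(O)CCC1(OS(C)(=O)=O)COC(=O)C1
F3 | step 7 | 8α,9α-dihydroxylabd-13-en-15,16-olide | C[C@@]1(O)CC[C@H]2C(C)(C)CCC[C@]2(C)[C@@]1(O)CCC1=CC(=O)OC1
F4 | step 7 | (13S)-8α-hydroxy-9α,13-epoxylabdan-15,16-olide | C[C@@]1(O)CC[C@H]2C(C)(C)CCC[C@]2(C)[C@@]12CC[C@]1(COC(=O)C1)O2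
F0 | step 13 | none | none
F5 | step 17 | (13R)-7β,8β;9α,13-diepoxy-6β-hydroxylabdan-15,16-olide | C[C@]12O[C@H]1[C@@H](O)[C@H]3C(C)(C)CCC[C@]3(C)[C@@]24CC[C@@]5(COC(=O)C5)O4
F6 | step 17 | (13R)-6β,7β-dihydroxy-9α,13-epoxylabd-8(17)-en-15,16-olide | C=C1[C@@H](O)[C@@H](O)[C@H]2C(C)(C)CCC[C@]2(C)[C@@]12CC[C@@]1(COC(=O)C1)O2
F7 | step 17 | (13R)-6β,7β-dihydroxy-9α,13-epoxylabdan-15,16-olide, 8α-methyl | C[C@@H]1[C@@H](O)[C@@H](O)[C@H]2C(C)(C)CCC[C@]2(C)[C@@]12CC[C@@]1(COC(=O)C1)O2
F8 | step 17 | (13R)-6β-hydroxy-7β-triethylsilyloxy-9α,13-epoxylabdan-15,16-olide | C[C@@H]1[C@@H](O[Si](CC)(CC)CC)[C@@H](O)[C@H]2C(C)(C)CCC[C@]2(C)[C@@]12CC[C@@]1(COC(=O)C1)O2
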